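The ring atoms are numbered C1(Me)=C2–C3–C4(O, iPr)–C5–C6. C4 is stereogenic only because the C1=C2 alkene lies on one side of it, so the route never passes through a symmetric ring. The alkene is carried as a preformed (Z)-alkenyl iodide, and the cyclohexene is closed at the C1–C6 single bond by a one-pot 9-BBN hydroboration and intramolecular B-alkyl Suzuki–Miyaura coupling. The precursor is an acyclic tertiary vinyl carbinol whose quaternary C4 comes from (R)-2-hydroxy-3-methylbutanoic acid by self-regeneration of stereocentres, with a temporary dioxolanone ring relaying the chirality. Acylation of the resulting (R)-terpinen-4-ol with 4-methoxy-3,5-diprenylbenzoic acid ends the synthesis.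

Key step: step 7

Assumption: (R)-2-hydroxy-3-methylbutanoic acid, 3,5-dibromo-4-methoxybenzoic acid and prenylboronic acid pinacol ester are taken as commercial; the target is R at C4.

Step 1
Reactants: 1 but-2-yn-1-ol
Product: 3 (Z)-3-iodobut-2-en-1-ol, via cyclic alkenylalanate 2 (not isolated)
Conditions: NaAlH2(OCH2CH2OMe)2 (Red-Al), THF, 0 °C to rt; EtOAc; then I2, THF, −78 °C to 0 °C
Reagents that add atoms: iodine, II
Why: Hydroxyl-directed trans-hydroalumination of the propargylic alcohol puts hydride on C2 and aluminium on C3 in a five-membered oxaluminacycle, and iodinolysis of the C–Al bond with retention fixes the Z geometry (iodine cis to CH2OH) that the later ring closure needs.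

Step 2
Reactants: 3 (Z)-3-iodobut-2-en-1-ol
Product: 4 (Z)-1-bromo-3-iodobut-2-ene
Conditions: PBr3 (0.4 equiv), Et2O, 0 °C
Reagents that add atoms: phosphorus tribromide, BrP(Br)Br
Why: SN2 bromination of the primary allylic alcohol with PBr3 should leave the alkenyl iodide and its Z geometry untouched.

Step 3
Reactants: 5 (R)-2-hydroxy-3-methylbutanoic acid; 6 pivalaldehyde
Product: 7 (2R,5R)-2-tert-butyl-5-(propan-2-yl)-1,3-dioxolan-4-one (cis)
Conditions: TsOH·H2O (cat.), H2SO4 (cat.), pentane, reflux, Dean–Stark; cis isomer purified by crystallization or chromatography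
Reagents that add atoms: none
Why: Acid-catalysed acetalization with water removal should favour the cis-dioxolanone, whose new acetal centre C2 (R) is set by the existing C5 centre and stores the chirality once C5 is enolized (self-regeneration of stereocentres).

Step 4
Reactants: 7 (2R,5R)-2-tert-butyl-5-(propan-2-yl)-1,3-dioxolan-4-one; 4 (Z)-1-bromo-3-iodobut-2-ene
Product: 9 (2R,5R)-2-tert-butyl-5-[(2Z)-3-iodobut-2-en-1-yl]-5-(propan-2-yl)-1,3-dioxolan-4-one, via lithium enolate 8 (not isolated)
Conditions: LiN(iPr)2 (LDA), THF, −78 °C; then 4, DMPU, −78 °C to −30 °C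
Reagents that add atoms: none
Why: Enolate alkylation in the self-regeneration-of-stereocentres manifold: the planar lithium enolate should be attacked by the reactive allylic bromide anti to the tert-butyl group, so the butenyl chain takes the place of the former hydrogen and the quaternary centre (future C4) is set with overall retention.

Step 5
Reactants: 9 (2R,5R)-2-tert-butyl-5-[(2Z)-3-iodobut-2-en-1-yl]-5-(propan-2-yl)-1,3-dioxolan-4-one
Product: 10 (2R,5R)-2-tert-butyl-5-[(2Z)-3-iodobut-2-en-1-yl]-5-(propan-2-yl)-1,3-dioxolan-4-ol (lactol; mixture of C4 epimers)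
Conditions: i-Bu2AlH (DIBAL-H, 1.2 equiv), CH2Cl2, −78 °C; aq. Rochelle salt
Reagents that add atoms: none
Why: Partial reduction of the lactone carbonyl by DIBAL-H should stop at the lactol because the tetrahedral aluminium hemiacetal is stable at −78 °C, and the alkenyl iodide is inert to the hydride.

Step 6
Reactants: 10 lactol
Product: 12 (3R,5Z)-6-iodo-3-(propan-2-yl)hepta-1,5-dien-3-ol, via hydroxy aldehyde 11 (not isolated)
Conditions: Ph3PCH3Br (3.5 equiv), KOt-Bu (3.4 equiv), THF, 0 °C; then 10, 0 °C to rt
Reagents that add atoms: methyltriphenylphosphonium bromide, C[P+](c1ccccc1)(c1ccccc1)c1ccccc1.[Br-]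
Why: Wittig methylenation of a lactol: base opens the hemiacetal, the resulting hemiacetal alkoxide expels pivalaldehyde to unmask α-hydroxy aldehyde 11, and the small ylide should convert the aldehyde into the C5=C6 vinyl group without touching the quaternary centre.

Step 7
Reactants: 12 (3R,5Z)-6-iodo-3-(propan-2-yl)hepta-1,5-dien-3-ol
Product: 14 (R)-terpinen-4-ol [(1R)-4-methyl-1-(propan-2-yl)cyclohex-3-en-1-ol], via B-alkyl-9-BBN 13 (not isolated)
Conditions: 9-BBN (9-borabicyclo[3.3.1]nonane, 2.5 equiv), THF, 0 °C to rt; then Pd(dppf)Cl2 (10 mol %), AsPh3 (10 mol %), aq. Cs2CO3, DMF/THF, 0.01 M, rt to 50 °C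
Reagents that add atoms: none
Why: 9-BBN should add anti-Markovnikov to the monosubstituted C5=C6 vinyl group only (the trisubstituted iodoalkene is inert), giving primary alkylborane 13; zerovalent palladium then inserts into the C1–I bond with retention, the base-activated B-alkyl group transmetalates, and reductive elimination from a seven-membered palladacycle forms C1–C6. This is an intramolecular B-alkyl Suzuki–Miyaura coupling, the hydroboration/cyclization known for halo-dienes. The six-membered ring is closed at the sp2 carbon C1 with the C1=C2 alkene kept endocyclic, which is possible only because the Z geometry holds the C1–Pd bond cis to the C3 tether. No stereocentre is created: C4 (R, from step 4) is untouched and the alkene cannot migrate, so the C3 and C5 arms stay distinct. The step needs cyclization over oligomerization, secured by dilution and the cis geometry, and reductive elimination over β-hydride elimination, secured by the wide-bite-angle dppf ligand.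

Step 8
Reactants: 15 3,5-dibromo-4-methoxybenzoic acid; 16 4,4,5,5-tetramethyl-2-(3-methylbut-2-en-1-yl)-1,3,2-dioxaborolane (prenylboronic acid pinacol ester, 3 equiv)
Product: 17 4-methoxy-3,5-bis(3-methylbut-2-en-1-yl)benzoic acid
Conditions: PdCl2(IPent)(3-chloropyridine) (cat.; IPent = 1,3-bis[2,6-di(pentan-3-yl)phenyl]imidazol-2-ylidene), 5 M aq. KOH, THF, 70 °C; then 1 M HCl
Reagents that add atoms: none
Why: Twofold Suzuki–Miyaura allyl–aryl coupling in which the bulky NHC palladium catalyst should let the allylpalladium intermediate settle in its less hindered primary σ-allyl form before reductive elimination, giving the linear (α) prenyl arene at both bromides while the carboxylate is tolerated by the aqueous base.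

Step 9
Reactants: 17 4-methoxy-3,5-bis(3-methylbut-2-en-1-yl)benzoic acid; 14 (R)-terpinen-4-ol
Product: 20 (1R)-4-methyl-1-(propan-2-yl)cyclohex-3-en-1-yl 4-methoxy-3,5-bis(3-methylbut-2-en-1-yl)benzoate (target), via acid chloride 18 (not isolated), via lithium alkoxide 19 (not isolated)
Conditions: 17, 1-chloro-N,N,2-trimethylprop-1-en-1-amine, CH2Cl2, 0 °C to rt; separately 14, n-BuLi, THF, −78 °C to 0 °C; combine, 0 °C to rt
Reagents that add atoms: none
Why: Nucleophilic acyl substitution of the hindered tertiary lithium alkoxide on the acid chloride, which is generated under neutral conditions so that the acid-sensitive prenyl groups survive; the C4–O bond is never broken, so the R configuration is retained.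

Compound list
1 | but-2-yn-1-ol | CC#CCO | starting material
2 | sodium cyclic alkenylalanate (2,5-dihydro-1,2-oxaluminole ate complex from 1 and Red-Al) | [Na+].CC1=CCO[Al-]1(OCCOC)OCCOC | intermediate (not isolated)
3 | (Z)-3-iodobut-2-en-1-ol | OC/C=C(/C)I | intermediate
4 | (Z)-1-bromo-3-iodobut-2-ene | BrC/C=C(/C)I | intermediate
5 | (R)-2-hydroxy-3-methylbutanoic acid | CC(C)[C@@H](O)C(=O)O | starting material
6 | pivalaldehyde (2,2-dimethylpropanal) | CC(C)(C)C=O | starting material
7 | (2R,5R)-2-tert-butyl-5-(propan-2-yl)-1,3-dioxolan-4-one (cis) | O=C1O[C@H](C(C)(C)C)O[C@@H]1C(C)C | intermediate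
8 | lithium enolate of 7 | [Li+].CC(C)C1=C([O-])O[C@H](C(C)(C)C)O1 | intermediate (not isolated)
9 | (2R,5R)-2-tert-butyl-5-[(2Z)-3-iodobut-2-en-1-yl]-5-(propan-2-yl)-1,3-dioxolan-4-one | O=C1O[C@H](C(C)(C)C)O[C@]1(C/C=C(/C)I)C(C)C | intermediate
10 | (2R,5R)-2-tert-butyl-5-[(2Z)-3-iodobut-2-en-1-yl]-5-(propan-2-yl)-1,3-dioxolan-4-ol (C4 epimers) | OC1O[C@H](C(C)(C)C)O[C@]1(C/C=C(/C)I)C(C)C | intermediate
11 | (2R,4Z)-2-hydroxy-5-iodo-2-(propan-2-yl)hex-4-enal | O=C[C@](O)(C(C)C)C/C=C(/C)I | intermediate (not isolated)
12 | (3R,5Z)-6-iodo-3-(propan-2-yl)hepta-1,5-dien-3-ol | C=C[C@](O)(C(C)C)C/C=C(/C)I | intermediate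
13 | 9-[(3R,5Z)-3-hydroxy-6-iodo-3-(propan-2-yl)hept-5-en-1-yl]-9-borabicyclo[3.3.1]nonane | CC(C)[C@@](O)(CCB1C2CCCC1CCC2)C/C=C(/C)I | intermediate (not isolated)
14 | (R)-terpinen-4-ol, (1R)-4-methyl-1-(propan-2-yl)cyclohex-3-en-1-ol | O[C@@]1(C(C)C)CC=C(C)CC1 | intermediate
15 | 3,5-dibromo-4-methoxybenzoic acid | COc1c(Br)cc(C(=O)O)cc1Br | starting material
16 | 4,4,5,5-tetramethyl-2-(3-methylbut-2-en-1-yl)-1,3,2-dioxaborolane | CC(C)=CCB1OC(C)(C)C(C)(C)O1 | starting material
17 | 4-methoxy-3,5-bis(3-methylbut-2-en-1-yl)benzoic acid | COc1c(CC=C(C)C)cc(C(=O)O)cc1CC=C(C)C | intermediate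
18 | 4-methoxy-3,5-bis(3-methylbut-2-en-1-yl)benzoyl chloride | COc1c(CC=C(C)C)cc(C(Cl)=O)cc1CC=C(C)C | intermediate (not isolated)
19 | lithium (1R)-4-methyl-1-(propan-2-yl)cyclohex-3-en-1-olate | [Li+].[O-][C@@]1(C(C)C)CC=C(C)CC1 | intermediate (not isolated)
20 | (1R)-4-methyl-1-(propan-2-yl)cyclohex-3-en-1-yl 4-methoxy-3,5-bis(3-methylbut-2-en-1-yl)benzoate | COc1c(CC=C(C)C)cc(C(=O)O[C@@]2(C(C)C)CC=C(C)CC2)cc1CC=C(C)C | target

Total step count: 9. Longest linear sequence: 7 steps (steps 1, 2, 4, 5, 6, 7 and 9).

Steps most likely to fail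

Step 7. Intermolecular coupling to oligomers, protodeboronation of the alkylborane, or β-hydride elimination from the alkylpalladium species may outrun the ring-closing reductive elimination. The fallback sets out from 12 and comes back at 14. Hydroboration of 12 with 9-BBN and oxidation with NaBO3 would give (3S,5Z)-6-iodo-3-(propan-2-yl)hept-5-ene-1,3-diol F1. Iodination of its primary hydroxyl (I2, PPh3, imidazole) would give (3S,5Z)-1,6-diiodo-3-(propan-2-yl)hept-5-en-3-ol F2. Zinc insertion into the primary C–I bond (Zn dust, LiCl, THF) followed by Pd(PPh3)4 would then close the same C1–C6 bond by an intramolecular Negishi coupling and deliver 14.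

Step 6. The lactol may open slowly, and the strongly basic ylide may dehydrohalogenate the alkenyl iodide or degrade the α-hydroxy aldehyde before methylenation. The fallback sets out from 9 and comes back at 12. Full reduction of 9 with LiBH4 (THF) would give (2R,4Z)-5-iodo-2-(propan-2-yl)hex-4-ene-1,2-diol F3. Selective tosylation of the primary hydroxyl (TsCl, pyridine) and closure with K2CO3 in MeOH would give (2R)-2-[(2Z)-3-iodobut-2-en-1-yl]-2-(propan-2-yl)oxirane F4. Excess dimethylsulfonium methylide (Me3SI, n-BuLi, THF, −10 °C to rt) would open the epoxide at its CH2 terminus and eliminate dimethyl sulfide, a one-carbon homologation to the allylic alcohol 12 that avoids the aldehyde.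

Step 9. Acylation of the hindered tertiary alkoxide may be slow, so that the prenyl-bearing acid chloride is consumed by side reactions and the alcohol is returned. The fallback sets out from 15 and 14 and comes back at 20. SOCl2 at reflux would convert 15 into the robust, more electrophilic 3,5-dibromo-4-methoxybenzoyl chloride F5, which can be used in excess and with heating against lithium alkoxide 19 to give (1R)-4-methyl-1-(propan-2-yl)cyclohex-3-en-1-yl 3,5-dibromo-4-methoxybenzoate F6. A twofold linear-selective Negishi coupling of F6 with prenylzinc bromide (Pd(OAc)2, CPhos, THF, rt) would then install both prenyl groups last and give 20.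

Further compounds
F1 | step 7 | (3S,5Z)-6-iodo-3-(propan-2-yl)hept-5-ene-1,3-diol | OCC[C@](O)(C(C)C)C/C=C(/C)I
F2 | step 7 | (3S,5Z)-1,6-diiodo-3-(propan-2-yl)hept-5-en-3-ol | ICC[C@](O)(C(C)C)C/C=C(/C)I
F3 | step 6 | (2R,4Z)-5-iodo-2-(propan-2-yl)hex-4-ene-1,2-diol | OC[C@](O)(C(C)C)C/C=C(/C)I
F4 | step 6 | (2R)-2-[(2Z)-3-iodobut-2-en-1-yl]-2-(propan-2-yl)oxirane | CC(C)[C@@]1(CO1)C/C=C(/C)I
F5 | step 9 | 3,5-dibromo-4-methoxybenzoyl chloride | COc1c(Br)cc(C(Cl)=O)cc1Br
F6 | step 9 | (1R)-4-methyl-1-(propan-2-yl)cyclohex-3-en-1-yl 3,5-dibromo-4-methoxybenzoate | COc1c(Br)cc(C(=O)O[C@@]2(C(C)C)CC=C(C)CC2)cc1Br
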